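A small charge of third substrate, 0.500 equiv, goes into maple, cedar and ash beside 1.80 equiv of coupling partner, and the target's survival in the heat is the thing to watch.

| flask | starting material | coupling partner | second substrate | third substrate | temperature | remark | time |
|---|---|---|---|---|---|---|---|
| gamma | 1 M | 0.90 equiv | 1 equiv | 0.50 equiv | 65 °C | run made earlier |  |
| delta | 1 M | 1.8 equiv | 1 equiv | 0.75 equiv | 85 °C | run made earlier |  |
| maple | 1.0 M | 1.80 equiv | 1.00 equiv | 0.500 equiv | 70 °C |  | 8.0 h |
| cedar | 1.0 M | 1.80 equiv | 1.00 equiv | 0.500 equiv |  | at 70 °C until 4.0 h, from then on at 100 °C | 8.0 h |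
| ash | 1.0 M | 1.80 equiv | 1.00 equiv | 0.500 equiv | 100 °C |  | 8.0 h |

- gamma (time / h: target / %, starting material / %): 0.500: 3.2, 97.6; 1.50: 6.9, 92.4; 3.00: 10.3, 89.9; 5.00: 13.1, 85.5; 6.00: 14.2, 85.4
- delta (time / h: target / %, starting material / %): 0.250: 11.4, 88.9; 0.500: 16.2, 83.1; 1.00: 22.0, 75.2; 1.33: 22.9, 72.7; 3.00: 20.5, 67.6

(each reading ± 0.5 percentage points)

- the analysis behind the earlier runs scatters by 0.5 percentage points, standard deviation

- which flask leads in amount of target, in percent of the starting material charged ("all alike" within 1.5 percentage points) (maple / cedar / ash / all alike)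
- how much target is there at the end, in percent of the starting material charged: maple
- how much target is there at the end, in percent of the starting material charged: cedar
- how much target is there at the end, in percent of the starting material charged: ash

1. The balance gap g is 100% minus target minus starting material. Delta shows 11.9% at 3.00 h.

2. The first-order loss constant k is g divided by mid-run target and by run time. Delta, with 22.9% near mid-run, gives 0.173 h⁻¹. Gamma's last two readings average 0.900% against a scatter of 0.5 percentage points, so its 0.0146 h⁻¹ is rough.

3. This reckoning takes a constant factor per degree: k grows 11.9-fold from 65 °C to 85 °C. That gives 0.0270 h⁻¹ at 70 °C and 1.11 h⁻¹ at 100 °C.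

4. The survivor share S is exp(−k × hot time), the part of the target made that is still target, counted as if all were made at the start. Maple: 80.5%. Cedar, on its stock at the change: 1.18%. Ash: 0.0140%.

5. Maple, held at 70 °C, keeps a larger share than cedar and ash. This reckoning gives shares, not amounts.

The forecast gives amounts: maple leads with 26%, cedar 1.2%, ash 0.3%. “Maple should plateau near 30%, then lose a little, ending around 26%.”

The flasks end at 36.7% for maple, 1.48% for cedar and 0.492% for ash, so maple leads.

    starting material + coupling partner → target (k = 3.39 × 10⁻⁵ L mol⁻¹ s⁻¹, Ea = 73.0 kJ mol⁻¹)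
    target ⇌ isomer of the product (K = 1.62, k = 2.05 × 10⁻⁶ s⁻¹, Ea = 128 kJ mol⁻¹, ΔH = 27.0 kJ mol⁻¹)
    third substrate + coupling partner → third product (k = 3.97 × 10⁻⁴ L mol⁻¹ s⁻¹, Ea = 59.0 kJ mol⁻¹)
    second substrate + coupling partner → second product (k = 3.31 × 10⁻⁵ L mol⁻¹ s⁻¹, Ea = 81.0 kJ mol⁻¹)
    coupling partner → decomposed reagent (k = 1.45 × 10⁻⁵ s⁻¹, Ea = 116 kJ mol⁻¹)
    target → over-reaction product (k = 6.02 × 10⁻⁶ s⁻¹, Ea = 126 kJ mol⁻¹)
    (constants at 70 °C)

Maple parts from the forecast in the amount made: it has used 43.1% of its starting material, and target is 85.2% of that, beside S of 80.5%. The neighbour, like ash but kept at 85 °C, takes k of 0.173 h⁻¹ for 8.0 h, so S is 25.1%. That flask has used 41.8% of its starting material and holds 12.1% target, a share of 28.9%.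

The earlier runs and the new flask stem from a simulated flask for an exercise; noise was put on by code.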